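The flavone is disconnected across ring C at C4a–C4 and O1–C2: ring A comes from 2,4-dimethoxybenzene-1,3,5-triol, and C2–C4 with ring B from a benzyl-protected ethyl aroylacetate. One acid-free thermal Mentzer condensation forms both bonds and the pyranone ring. It exploits the symmetry of ring A: the only unsubstituted carbon (future C4a) sits between two equivalent hydroxyls (future C5–OH and O1 on C8a), so C-acylation and closure can give only the 5,7-dihydroxy-6,8-dimethoxy pattern. The precursors are the free triol, released by hydrogenolysis just before use, and ethyl 3-[3,6-bis(benzyloxy)-2-methoxyphenyl]-3-oxopropanoate; a final debenzylation gives the target.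

Key step: step 7

Remark: the target has no stereocentre and rotation about C2–C1' is free, so it is a single achiral compound and no step has to set configuration; 1,3,5-tris(benzyloxy)benzene is taken as a catalogue compound.

Step 1
Reactants: 1 1,3,5-tris(benzyloxy)benzene
Product: 2 1,3,5-tris(benzyloxy)-2,4-dibromobenzene
Conditions: NBS (2.05 equiv), CH2Cl2, 0 °C to rt, dark
Reagents that add atoms: N-bromosuccinimide, O=C1CCC(=O)N1Br
Why: Electrophilic aromatic bromination: the phloroglucinol core is far more electron-rich than the benzyl rings, and two equivalents of NBS in the dark should halt at the 2,4-dibromide because each bromine lowers the reactivity of the one remaining position.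

Step 2
Reactants: 2 1,3,5-tris(benzyloxy)-2,4-dibromobenzene
Product: 3 1,3,5-tris(benzyloxy)-2,4-dimethoxybenzene
Conditions: NaOMe (excess, 25% in MeOH), CuBr (cat.), DMF, 110 °C, N2
Reagents that add atoms: sodium methoxide, C[O-].[Na+]
Why: Copper(I)-catalysed Ullmann-type methoxylation replaces both aryl bromides by methoxide, a reaction known to tolerate ortho alkoxy groups, while benzyl ethers are inert to methoxide.

Step 3
Reactants: 3 1,3,5-tris(benzyloxy)-2,4-dimethoxybenzene
Product: 4 2,4-dimethoxybenzene-1,3,5-triol
Conditions: H2 (1 atm), 10% Pd/C, EtOAc–MeOH, rt; filtered and concentrated under Ar, used at once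
Reagents that add atoms: none
Why: Catalytic hydrogenolysis cleaves the three O-benzyl bonds but not the aryl methyl ethers, and it frees the oxidation-prone triol under neutral, non-aqueous conditions.

Step 4
Reactants: 5 2'-hydroxy-6'-methoxyacetophenone
Product: 7 1-(3,6-dihydroxy-2-methoxyphenyl)ethanone, via aryl sulfate 6 (not isolated)
Conditions: K2S2O8, aq. KOH, 0–20 °C; acidify and recover unreacted 5 (Et2O); then aq. HCl, Na2SO3, 90 °C
Reagents that add atoms: potassium peroxodisulfate, [K+].[K+].[O-]S(=O)(=O)OOS(=O)(=O)[O-]
Why: Elbs persulfate oxidation: the phenoxide of 5 attacks a peroxide oxygen of peroxodisulfate through the carbon para to its oxygen (C5'), and acid hydrolysis of the resulting aryl sulfate 6 should give the hydroquinone, with unreacted 5 recovered beforehand.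

Step 5
Reactants: 7 1-(3,6-dihydroxy-2-methoxyphenyl)ethanone
Product: 8 1-[3,6-bis(benzyloxy)-2-methoxyphenyl]ethanone
Conditions: BnBr (2.4 equiv), K2CO3, KI (cat.), DMF, 70 °C, Ar
Reagents that add atoms: benzyl bromide, BrCc1ccccc1
Why: Williamson etherification of both phenoxides with benzyl bromide, with warming needed for the hydroxyl that is hydrogen-bonded to the acetyl group and argon to keep the hydroquinone from oxidising.

Step 6
Reactants: 8 1-[3,6-bis(benzyloxy)-2-methoxyphenyl]ethanone; 9 diethyl carbonate
Product: 10 ethyl 3-[3,6-bis(benzyloxy)-2-methoxyphenyl]-3-oxopropanoate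
Conditions: NaH (3 equiv), (EtO)2CO (excess), toluene, 100 °C; then cold aq. HCl
Reagents that add atoms: diethyl carbonate (9), CCOC(=O)OCC
Why: Crossed Claisen condensation: the methyl-ketone enolate is acylated by non-enolisable diethyl carbonate and deprotonation of the β-ketoester drives the equilibrium, the benzyl and methyl ethers being inert to NaH.

Step 7
Reactants: 4 2,4-dimethoxybenzene-1,3,5-triol; 10 ethyl 3-[3,6-bis(benzyloxy)-2-methoxyphenyl]-3-oxopropanoate
Product: 13 2-[3,6-bis(benzyloxy)-2-methoxyphenyl]-5,7-dihydroxy-6,8-dimethoxychromen-4-one, via aroylketene 11 (not isolated), via diketone 12 (not isolated)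
Conditions: 4 (1 equiv), 10 (1.5 equiv), neat melt (or minimal Ph2O), 240–250 °C, Ar stream to carry off EtOH and H2O, 1–2 h
Reagents that add atoms: none
Why: At about 240 °C ketoester 10 should lose ethanol to give aroylketene 11 (any O-aryl ester formed reversibly feeds the same ketene back), which acylates the single unsubstituted ring carbon of 4, the most nucleophilic site because it is ortho or para to all three hydroxyls, and so forms C4a–C4 of diketone 12. The closest known reaction type is the Mentzer (thermal, Simonis-type) pyrone synthesis, which gives 5,7-dihydroxyflavones from phloroglucinols and ethyl aroylacetates. Ring C then closes by 6-exo-trig addition of an ortho hydroxyl to the aryl ketone carbonyl (O1–C2), and the hemiketal loses water to give the aromatic 4-pyranone. No stereocentre is formed. Regioselectivity needs no control, because 4 has a mirror plane through its C–H carbon and the two flanking hydroxyls are equivalent, so either closure, and any Wessely–Moser ring opening and reclosure, leads to the same 5,7-dihydroxy-6,8-dimethoxy pattern. Chemoselectivity for the flavone over the Pechmann 4-arylcoumarin rests on the absence of acid and on the 2,6-disubstituted aryl ketone, whose carbonyl is shielded from intermolecular attack by the ring carbon, while the benzyl ethers leave no free ring-B hydroxyl that could lactonise.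

Step 8
Reactants: 13 2-[3,6-bis(benzyloxy)-2-methoxyphenyl]-5,7-dihydroxy-6,8-dimethoxychromen-4-one
Product: 14 5,7,3',6'-tetrahydroxy-6,8,2'-trimethoxyflavone
Conditions: H2 (1 atm), 10% Pd/C, THF–MeOH, rt; filtered under Ar
Reagents that add atoms: none
Why: Hydrogenolysis of the two aryl benzyl ethers over Pd/C at 1 atm is much faster than reduction of the flavone C2=C3 bond, and methyl ethers and free phenols are unaffected, so 14 should result directly.

Compound list
1 | 1,3,5-tris(benzyloxy)benzene | c1ccc(COc2cc(OCc3ccccc3)cc(OCc3ccccc3)c2)cc1 | starting material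
2 | 1,3,5-tris(benzyloxy)-2,4-dibromobenzene | Brc1c(OCc2ccccc2)cc(OCc2ccccc2)c(Br)c1OCc1ccccc1 | intermediate
3 | 1,3,5-tris(benzyloxy)-2,4-dimethoxybenzene | COc1c(OCc2ccccc2)cc(OCc2ccccc2)c(OC)c1OCc1ccccc1 | intermediate
4 | 2,4-dimethoxybenzene-1,3,5-triol | COc1c(O)cc(O)c(OC)c1O | intermediate
5 | 2'-hydroxy-6'-methoxyacetophenone | CC(=O)c1c(O)cccc1OC | starting material
6 | potassium 3-acetyl-4-hydroxy-2-methoxyphenyl sulfate | CC(=O)c1c(O)ccc(OS(=O)(=O)[O-])c1OC.[K+] | intermediate
7 | 1-(3,6-dihydroxy-2-methoxyphenyl)ethanone | CC(=O)c1c(O)ccc(O)c1OC | intermediate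
8 | 1-[3,6-bis(benzyloxy)-2-methoxyphenyl]ethanone | CC(=O)c1c(OCc2ccccc2)ccc(OCc2ccccc2)c1OC | intermediate
9 | diethyl carbonate | CCOC(=O)OCC | starting material
10 | ethyl 3-[3,6-bis(benzyloxy)-2-methoxyphenyl]-3-oxopropanoate | CCOC(=O)CC(=O)c1c(OC)c(OCc2ccccc2)ccc1OCc1ccccc1 | intermediate
11 | [3,6-bis(benzyloxy)-2-methoxybenzoyl]ketene, i.e. 3-[3,6-bis(benzyloxy)-2-methoxyphenyl]-3-oxoprop-1-en-1-one | O=C=CC(=O)c1c(OC)c(OCc2ccccc2)ccc1OCc1ccccc1 | intermediate
12 | 1-[3,6-bis(benzyloxy)-2-methoxyphenyl]-3-(2,4,6-trihydroxy-3,5-dimethoxyphenyl)propane-1,3-dione | COc1c(O)c(OC)c(O)c(C(=O)CC(=O)c2c(OC)c(OCc3ccccc3)ccc2OCc2ccccc2)c1O | intermediate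
13 | 2-[3,6-bis(benzyloxy)-2-methoxyphenyl]-5,7-dihydroxy-6,8-dimethoxychromen-4-one | COc1c(OCc2ccccc2)ccc(OCc2ccccc2)c1-c1cc(=O)c2c(O)c(OC)c(O)c(OC)c2o1 | intermediate
14 | 5,7,3',6'-tetrahydroxy-6,8,2'-trimethoxyflavone, i.e. 2-(3,6-dihydroxy-2-methoxyphenyl)-5,7-dihydroxy-6,8-dimethoxychromen-4-one | COc1c(O)ccc(O)c1-c1cc(=O)c2c(O)c(OC)c(O)c(OC)c2o1 | target

Total step count: 8.
Longest linear sequence: 5 steps (steps 1, 2, 3, 7, 8; the ring-B branch, steps 4, 5, 6, 7, 8, is equally long).

Steps most likely to fail

Step 7. The aroylketene may be consumed by self-condensation, or acyl transfer may stop at oxygen, before the ring carbon is acylated. Benzyl groups may also migrate or be lost in the hot phenolic melt, and the triol may be oxidised. The fallback builds the same diketone stepwise at low temperature by enolate acylation. It sets out from 4 and 8 and comes back to the route at 12, which is then closed to 13. Triol 4 is C-acetylated (AcOH, BF3·OEt2, 80 °C, Friedel–Crafts acylation at its only free carbon) to 1-(2,4,6-trihydroxy-3,5-dimethoxyphenyl)ethanone F1. Ketone 8 is degraded by the haloform reaction (NaOBr, aq. dioxane) to 3,6-bis(benzyloxy)-2-methoxybenzoic acid F2. Oxalyl chloride with catalytic DMF in CH2Cl2 converts F2 into 3,6-bis(benzyloxy)-2-methoxybenzoyl chloride F3. The lithium polyanion of F1 (LiHMDS, 5 equiv, THF, −78 °C) should be acylated at the enolate carbon by F3, giving 12 after acidification. Brief warming of 12 in AcOH with a trace of H2SO4 (95 °C) should cyclodehydrate it to 13.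

Step 2. Reductive loss of bromine and stalling after the first substitution are possible at positions flanked by two benzyloxy groups. The fallback reverses the polarity and makes the aryl carbon the nucleophile. It sets out from 2 and comes back at 3. n-BuLi is added to 2 in the presence of B(OiPr)3 (in situ quench, THF–toluene, −78 °C), so each aryllithium is trapped as it forms. This should give tetraisopropyl [2,4,6-tris(benzyloxy)-1,3-phenylene]bis(boronate) F4, which is not isolated. Oxidation in the same flask with H2O2/NaOH should give 2,4,6-tris(benzyloxy)benzene-1,3-diol F5. O-Methylation of F5 (MeI, K2CO3, acetone) gives 3.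

Step 8. Saturation of the C2–C3 double bond under hydrogen, or aerial oxidation of the ring-B hydroquinone on the catalyst during filtration, may erode the product. The fallback is a non-reductive Lewis-acid debenzylation that sets out from 13 and comes back at 14 with no new intermediate. BCl3 with pentamethylbenzene as benzyl-cation scavenger (CH2Cl2, −78 °C, then MeOH quench) should cleave only the two benzyl ethers. Aryl methyl ethers are not cleaved at this temperature.

Further compounds
F1 | step 7 | 1-(2,4,6-trihydroxy-3,5-dimethoxyphenyl)ethanone | CC(=O)c1c(O)c(OC)c(O)c(OC)c1O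
F2 | step 7 | 3,6-bis(benzyloxy)-2-methoxybenzoic acid | OC(=O)c1c(OC)c(OCc2ccccc2)ccc1OCc1ccccc1
F3 | step 7 | 3,6-bis(benzyloxy)-2-methoxybenzoyl chloride | ClC(=O)c1c(OC)c(OCc2ccccc2)ccc1OCc1ccccc1
F4 | step 2 | tetraisopropyl [2,4,6-tris(benzyloxy)-1,3-phenylene]bis(boronate) | CC(C)OB(OC(C)C)c1c(OCc2ccccc2)cc(OCc2ccccc2)c(B(OC(C)C)OC(C)C)c1OCc1ccccc1
F5 | step 2 | 2,4,6-tris(benzyloxy)benzene-1,3-diol | Oc1c(OCc2ccccc2)cc(OCc2ccccc2)c(O)c1OCc1ccccc1
F0 | step 8 | none | none
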